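**Retrosynthetic overview**

1. Feature: each ring A (C4a, C5, C6, C7, C8, C8a, with oxygen on C5, C7 and C8a and the C4 ketone on C4a) is an acylphloroglucinol, that is a triketide chain folded onto the C4 (or C4'') carbonyl; unit 1 is 5,7-dihydroxy, unit 2 is 5''-hydroxy-7''-methoxy.
2. Last disconnection: O1–C2 and O1''–C2'' of both rings C, by a catalyst-controlled double oxa-Michael closure of a 3,3''-linked bis-chalcone; C3 and C3'' relax to 2,3-trans.
3. Key disconnection: C4a–C8a and C4a''–C8a'' of both rings A, by two Claisen folds of a bis(4-methoxybenzylidene)succinyl core carrying a free 3,5,7-triketo ester chain and a 3-O-methylated chain. The methylated chain is stored as its lactone (a 4-methoxy-2-pyrone), because the open chain relactonises under base; the cyclisation base opens it in the same flask.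
4. The chains come from C-acylation of lithiated 4-methoxy-6-methyl-2-pyrone and of the methyl 3,5-dioxohexanoate trianion by the two carboxyls, in turn, of a bis(4-methoxybenzylidene)succinic half-ester made by two Stobbe condensations.
5. Ring order: rings B are bought; both rings A form in step 7; both rings C form in step 8.

Key step: step 7

Assumption: the thiourea of step 8 is taken as whichever pseudoenantiomer, quinidine- or quinine-derived, gives the 2S sense at both C2 centres.

**Route**

Step 1
Reactants: 1 dimethyl succinate; 2 4-methoxybenzaldehyde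
Product: 3 (E)-3-(methoxycarbonyl)-4-(4-methoxyphenyl)but-3-enoic acid
Conditions: NaOMe, MeOH, reflux; then aq HCl
Reagents that add atoms: none
Why: Stobbe condensation, in which the succinate enolate adds to the aldehyde, the alkoxide lactonises onto the distal ester and base-induced opening of the paraconic ester gives the half-ester salt irreversibly, with the aryl group trans to the retained ester (E) for steric reasons.

Step 2
Reactants: 3 (E)-3-(methoxycarbonyl)-4-(4-methoxyphenyl)but-3-enoic acid
Product: 4 4-tert-butyl 1-methyl (E)-2-(4-methoxybenzylidene)butanedioate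
Conditions: Cl3CC(=NH)OtBu, CH2Cl2/cyclohexane, 25 °C
Reagents that add atoms: tert-butyl 2,2,2-trichloroacetimidate, CC(C)(C)OC(=N)C(Cl)(Cl)Cl
Why: imidate esterification, in which the substrate acid protonates the trichloroacetimidate and its carboxylate takes up the tert-butyl cation, so only the free carboxyl is esterified and the conjugated methyl ester is untouched.

Step 3
Reactants: 4 4-tert-butyl 1-methyl (E)-2-(4-methoxybenzylidene)butanedioate; 2 4-methoxybenzaldehyde
Product: 5 (2E,3E)-4-tert-butoxy-2,3-bis(4-methoxybenzylidene)-4-oxobutanoic acid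
Conditions: KOtBu, t-BuOH, 80 °C; then aq HCl
Reagents that add atoms: none
Why: second Stobbe condensation, in which only the methylene next to the tert-butyl ester can be deprotonated and its aldol alkoxide can lactonise only onto the methyl ester (five-membered ring), so ring opening frees that carboxyl, keeps the tert-butyl ester and forms the new arylidene again as E.

Step 4
Reactants: 5 (2E,3E)-4-tert-butoxy-2,3-bis(4-methoxybenzylidene)-4-oxobutanoic acid; 6 4-methoxy-6-methyl-2H-pyran-2-one
Product: 8 tert-butyl (2E,3E)-2,3-bis(4-methoxybenzylidene)-5-(4-methoxy-2-oxo-2H-pyran-6-yl)-4-oxopentanoate, via acyl imidazole 7 (not isolated)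
Conditions: 1,1'-carbonyldiimidazole (CDI), THF, 25 °C; then add to 6 + LiN(iPr)2 (3.2 equiv each), THF, −78 → −30 °C; aq HCl
Reagents that add atoms: none
Why: crossed Claisen-type C-acylation, in which LiN(iPr)2 deprotonates the 6-methyl group of the pyrone (vinylogous ester enolate) and this carbanion attacks the acyl imidazole, the most electrophilic carbonyl present, while the excess carbanion absorbs the imidazole N–H and turns the more acidic product into its enolate, which stops a second addition.

Step 5
Reactants: 8 tert-butyl (2E,3E)-2,3-bis(4-methoxybenzylidene)-5-(4-methoxy-2-oxo-2H-pyran-6-yl)-4-oxopentanoate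
Product: 9 (2E,3E)-2,3-bis(4-methoxybenzylidene)-5-(4-methoxy-2-oxo-2H-pyran-6-yl)-4-oxopentanoic acid
Conditions: CF3CO2H, CH2Cl2, 0 → 25 °C
Reagents that add atoms: none
Why: acidolysis of the tert-butyl ester with loss of the tert-butyl cation as isobutene, orthogonal to the pyrone, the enolisable ketone, the aryl methyl ethers and the dienone.

Step 6
Reactants: 9 (2E,3E)-2,3-bis(4-methoxybenzylidene)-5-(4-methoxy-2-oxo-2H-pyran-6-yl)-4-oxopentanoic acid; 10 methyl 3,5-dioxohexanoate
Product: 12 methyl (8E,9E)-8,9-bis(4-methoxybenzylidene)-11-(4-methoxy-2-oxo-2H-pyran-6-yl)-3,5,7,10-tetraoxoundecanoate, via acyl imidazole 11 (not isolated)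
Conditions: CDI, THF, 25 °C; then add to 10 (4.5 equiv) + LiN(iPr)2 (13.5 equiv), THF, 0 °C then −78 °C; cold aq HCl; product used promptly
Reagents that add atoms: none
Why: terminal C-acylation of a 3,5-diketo ester trianion (polyketide-type chain extension), in which the last-formed and most basic C6 carbanion attacks the acyl imidazole in 1,2-fashion while the pyronylmethyl ketone sits protected as its enolate, and should 11 first close to its enol lactone, that enol ester is opened by the same carbanion to the same product.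

Step 7
Reactants: 12 methyl (8E,9E)-8,9-bis(4-methoxybenzylidene)-11-(4-methoxy-2-oxo-2H-pyran-6-yl)-3,5,7,10-tetraoxoundecanoate
Product: 14 (2E,3E)-1-(2,6-dihydroxy-4-methoxyphenyl)-2,3-bis(4-methoxybenzylidene)-4-(2,4,6-trihydroxyphenyl)butane-1,4-dione, via open-chain methoxyenoate triketo ester 13 (not isolated)
Conditions: Mg(OMe)2 (10 equiv), MeOH, 25 °C then 65 °C, dark; then ice-cold 1 M HCl
Reagents that add atoms: none
Why: Proposed new method: Mg(OMe)2 opens the 4-methoxy-2-pyrone of 12 by methanolysis at the lactone carbonyl to the (E)-3-methoxy-enoate, so that 13 holds both chains as Mg2+ chelates of their 5,7-diketone units (each chain numbered from its ester carbon C1), whose central carbon C6 attacks the terminal ester carbon C1 of its own chain (intramolecular Claisen condensation), methoxide leaves and the ring enolises to the arene. The closest known reaction type is the biomimetic Claisen cyclisation of one 3,5,7-triketo ester, or of one 6-(2-oxoalkyl)-2-pyrone, to an acylphloroglucinol with Mg(OMe)2 or hydroxide; what has not been shown is the two-fold fold on a cross-conjugated dienedione with one O-methylated chain. Each ring A closes 6-exo-trig at the ester carbonyl and gives one new bond, C4a–C8a in unit 1 and C4a''–C8a'' in unit 2, the (E)-enol ether holding C1 cis to C4 as the fold requires. No stereocentre is formed and both arylidene double bonds should keep their E geometry. The step needs Claisen closure to win over aldol closure (C2 onto the C7 ketone), over retro-Claisen cleavage and over oxa-Michael addition of chain enolates or of the new phenoxides to the enones: chelation by Mg2+ makes C6 the nucleophile and holds the C7 carbonyl in an unreactive chelate, the methyl enol ether removes the C2 nucleophile of the unit 2 chain and ends as the 7''-methoxy group, and the polyphenoxide is expected to stay open-chain until the cold acid quench. If the free chain folds before the pyrone opens, the same product 14 results.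

Step 8
Reactants: 14 (2E,3E)-1-(2,6-dihydroxy-4-methoxyphenyl)-2,3-bis(4-methoxybenzylidene)-4-(2,4,6-trihydroxyphenyl)butane-1,4-dione
Product: 15 Ruixianglangdusu B, (2S,3R,2''S,3''R)-5,7,5''-trihydroxy-7''-methoxy-2,2''-bis(4-methoxyphenyl)-3,3''-biflavanone
Conditions: 1-[3,5-bis(trifluoromethyl)phenyl]-3-(6'-methoxycinchonan-9-yl)thiourea (20 mol %; 9-epi series, the appropriate pseudoenantiomer for 15), toluene/THF (9:1), −20 → 25 °C, dark
Reagents that add atoms: none
Why: organocatalytic asymmetric intramolecular oxa-Michael addition (chalcone-to-flavanone cyclisation), in which the quinuclidine nitrogen deprotonates one of the two equivalent ortho-hydroxyls of each ring A while the thiourea binds the enone carbonyl, the phenoxide adds 6-endo-trig to one face of each benzylic β-carbon so that the catalyst sets C2 and C2'' as S, and C3 and C3'', formed by enol protonation and epimerisable through the same enol, settle in the 2,3-trans diequatorial arrangement (3R, 3''R).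

**Compound list**

1 | dimethyl succinate | COC(=O)CCC(=O)OC | starting material
2 | 4-methoxybenzaldehyde | COc1ccc(C=O)cc1 | starting material
3 | (E)-3-(methoxycarbonyl)-4-(4-methoxyphenyl)but-3-enoic acid | COC(=O)/C(=C/c1ccc(OC)cc1)CC(=O)O | intermediate
4 | 4-tert-butyl 1-methyl (E)-2-(4-methoxybenzylidene)butanedioate | COC(=O)/C(=C/c1ccc(OC)cc1)CC(=O)OC(C)(C)C | intermediate
5 | (2E,3E)-4-tert-butoxy-2,3-bis(4-methoxybenzylidene)-4-oxobutanoic acid | CC(C)(C)OC(=O)/C(=C/c1ccc(OC)cc1)C(=C/c1ccc(OC)cc1)\C(=O)O | intermediate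
6 | 4-methoxy-6-methyl-2H-pyran-2-one | COC1=CC(=O)OC(C)=C1 | starting material
7 | tert-butyl (2E,3E)-4-(1H-imidazol-1-yl)-2,3-bis(4-methoxybenzylidene)-4-oxobutanoate (acyl imidazole of 5, formed in the flask, not isolated) | CC(C)(C)OC(=O)/C(=C/c1ccc(OC)cc1)C(=C/c1ccc(OC)cc1)\C(=O)n1ccnc1 | intermediate
8 | tert-butyl (2E,3E)-2,3-bis(4-methoxybenzylidene)-5-(4-methoxy-2-oxo-2H-pyran-6-yl)-4-oxopentanoate | CC(C)(C)OC(=O)/C(=C/c1ccc(OC)cc1)C(=C/c1ccc(OC)cc1)\C(=O)CC1=CC(OC)=CC(=O)O1 | intermediate
9 | (2E,3E)-2,3-bis(4-methoxybenzylidene)-5-(4-methoxy-2-oxo-2H-pyran-6-yl)-4-oxopentanoic acid | OC(=O)/C(=C/c1ccc(OC)cc1)C(=C/c1ccc(OC)cc1)\C(=O)CC1=CC(OC)=CC(=O)O1 | intermediate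
10 | methyl 3,5-dioxohexanoate | COC(=O)CC(=O)CC(C)=O | starting material
11 | 6-[(3E,4E)-5-(1H-imidazol-1-yl)-3,4-bis(4-methoxybenzylidene)-2,5-dioxopentyl]-4-methoxy-2H-pyran-2-one (acyl imidazole of 9, formed in the flask, not isolated) | O=C(n1ccnc1)/C(=C/c1ccc(OC)cc1)C(=C/c1ccc(OC)cc1)\C(=O)CC1=CC(OC)=CC(=O)O1 | intermediate
12 | methyl (8E,9E)-8,9-bis(4-methoxybenzylidene)-11-(4-methoxy-2-oxo-2H-pyran-6-yl)-3,5,7,10-tetraoxoundecanoate | COC(=O)CC(=O)CC(=O)CC(=O)/C(=C/c1ccc(OC)cc1)C(=C/c1ccc(OC)cc1)\C(=O)CC1=CC(OC)=CC(=O)O1 | intermediate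
13 | dimethyl (2E,8E,9E)-3-methoxy-8,9-bis(4-methoxybenzylidene)-5,7,10,12,14-pentaoxohexadec-2-enedioate (open-chain fold precursor, formed in the flask as its Mg2+ chelate, not isolated) | COC(=O)CC(=O)CC(=O)CC(=O)/C(=C/c1ccc(OC)cc1)C(=C/c1ccc(OC)cc1)\C(=O)CC(=O)C/C(OC)=C\C(=O)OC | intermediate
14 | (2E,3E)-1-(2,6-dihydroxy-4-methoxyphenyl)-2,3-bis(4-methoxybenzylidene)-4-(2,4,6-trihydroxyphenyl)butane-1,4-dione (bis-chalcone) | COc1ccc(/C=C(/C(=O)c2c(O)cc(O)cc2O)C(=C/c2ccc(OC)cc2)\C(=O)c2c(O)cc(OC)cc2O)cc1 | intermediate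
15 | Ruixianglangdusu B, (2S,3R,2''S,3''R)-5,7,5''-trihydroxy-7''-methoxy-2,2''-bis(4-methoxyphenyl)-3,3''-biflavanone | COc1ccc([C@H]2Oc3cc(O)cc(O)c3C(=O)[C@@H]2[C@H]2C(=O)c3c(O)cc(OC)cc3O[C@@H]2c2ccc(OC)cc2)cc1 | target

**Step count and risks**

Total step count: 8. Longest linear sequence: 8 steps (1 and 2 to 15); 6 and 10 are bought.

Steps most likely to fail:

Step 7 (proposed new method). The O-methylated chain may fold by aldol closure or stay as the pyrone, methoxide may cleave the diketones by retro-Claisen reaction, and the new phenoxides may add to the enones before the quench, which would close rings C without control. Fallback (sets out from 5, returns at 14; known aryllithium acylation in place of the fold): CF3CO2H cleaves the tert-butyl ester of 5 to the diacid (2E,3E)-2,3-bis(4-methoxybenzylidene)succinic acid F1 and acetyl chloride then closes F1 to the anhydride (3E,4E)-3,4-bis(4-methoxybenzylidene)dihydrofuran-2,5-dione F2 in the usual way for such diacids. The protected arene 1-methoxy-3,5-bis(methoxymethoxy)benzene F3 is made from 5-methoxyresorcinol with MOMCl and i-Pr2NEt. Lithiation of F3 between its two methoxymethoxy groups (n-BuLi, THF, 0 °C) gives an aryllithium that opens F2 at −78 °C to the keto acid (2E,3E)-4-[4-methoxy-2,6-bis(methoxymethoxy)phenyl]-2,3-bis(4-methoxybenzylidene)-4-oxobutanoic acid F4 in one addition. CDI turns F4 into its acyl imidazole (2E,3E)-1-(1H-imidazol-1-yl)-4-[4-methoxy-2,6-bis(methoxymethoxy)phenyl]-2,3-bis(4-methoxybenzylidene)butane-1,4-dione F5 in THF at 25 °C, and F5 is used without isolation. The second arene 1,3,5-tris(methoxymethoxy)benzene F6 is made from phloroglucinol with MOMCl and i-Pr2NEt; the 2-lithio derivative of F6 (n-BuLi, THF, 0 °C) is acylated by F5 at −78 °C to the penta-MOM ether (2E,3E)-1-[4-methoxy-2,6-bis(methoxymethoxy)phenyl]-2,3-bis(4-methoxybenzylidene)-4-[2,4,6-tris(methoxymethoxy)phenyl]butane-1,4-dione F7 as the protected bis-chalcone. HCl in MeOH at 25 °C removes the five MOM groups of F7 and delivers 14 for step 8.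

Step 8. Facial control may be incomplete at the two β-carbons, since the second closure takes place on a substrate that is already chiral and may be mismatched; the very reactive 2',6'-dihydroxy enones may close without the catalyst; and C2 configuration may be lost by retro-oxa-Michael opening while C3 equilibrates. Fallback (sets out from 14, returns at 15; thermodynamic closure and resolution instead of catalyst control): NaOAc in refluxing EtOH closes both rings C under equilibrating conditions to the 2,3-trans, 2'',3''-trans biflavanones, which form two racemates. The first racemate holds 15 and its mirror image, the (2R,3S,2''R,3''S)-biflavanone F8 of the same constitution. The second racemate holds the (2S,3R,2''R,3''S)-biflavanone F9 and the (2R,3S,2''S,3''R)-biflavanone F10 as the unlike pair. The two racemates are separated on silica, the mixture of F9 and F10 is returned to the equilibration, and 15 is separated from F8 by preparative HPLC on a cellulose tris(3,5-dimethylphenylcarbamate) phase.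

Step 6. Imidazole, the acidic pyronylmethylene ketone and the product may quench the trianion by proton transfer; this hard carbanion may attack the pyrone carbonyl or add in conjugate fashion to the enones; and the activated γ-keto acid may close to an unreactive pseudo-acid derivative. Fallback (sets out from 9 by way of 11, returns at 12; dioxinone-masked chain and ketene trapping instead of the free trianion): the keto-dioxinone 2,2-dimethyl-6-(2-oxopropyl)-4H-1,3-dioxin-4-one F11 is made from 2,2,6-trimethyl-4H-1,3-dioxin-4-one with LiN(iPr)2 and acetyl chloride. The dianion of F11 (LiN(iPr)2, 2 equiv per F11, THF, −78 °C, used in threefold excess) is C-acylated at its terminal methyl by 11 to the diketo-dioxinone 6-[(5E,6E)-5,6-bis(4-methoxybenzylidene)-8-(4-methoxy-2-oxo-2H-pyran-6-yl)-2,4,7-trioxooctyl]-2,2-dimethyl-4H-1,3-dioxin-4-one F12 after a cold acid quench. Heating F12 in toluene with MeOH at 110 °C expels acetone by retro-[4+2] cleavage, and MeOH traps the acylketene as the methyl ester 12.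

**Further compounds**

F1 | step 7 | (2E,3E)-2,3-bis(4-methoxybenzylidene)succinic acid | OC(=O)/C(=C/c1ccc(OC)cc1)C(=C/c1ccc(OC)cc1)\C(=O)O
F2 | step 7 | (3E,4E)-3,4-bis(4-methoxybenzylidene)dihydrofuran-2,5-dione | O1C(=O)/C(=C/c2ccc(OC)cc2)C(=C/c2ccc(OC)cc2)\C1=O
F3 | step 7 | 1-methoxy-3,5-bis(methoxymethoxy)benzene | COCOc1cc(OC)cc(OCOC)c1
F4 | step 7 | (2E,3E)-4-[4-methoxy-2,6-bis(methoxymethoxy)phenyl]-2,3-bis(4-methoxybenzylidene)-4-oxobutanoic acid | OC(=O)/C(=C/c1ccc(OC)cc1)C(=C/c1ccc(OC)cc1)\C(=O)c1c(OCOC)cc(OC)cc1OCOC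
F5 | step 7 | (2E,3E)-1-(1H-imidazol-1-yl)-4-[4-methoxy-2,6-bis(methoxymethoxy)phenyl]-2,3-bis(4-methoxybenzylidene)butane-1,4-dione (acyl imidazole of F4, not isolated) | O=C(n1ccnc1)/C(=C/c1ccc(OC)cc1)C(=C/c1ccc(OC)cc1)\C(=O)c1c(OCOC)cc(OC)cc1OCOC
F6 | step 7 | 1,3,5-tris(methoxymethoxy)benzene | COCOc1cc(OCOC)cc(OCOC)c1
F7 | step 7 | (2E,3E)-1-[4-methoxy-2,6-bis(methoxymethoxy)phenyl]-2,3-bis(4-methoxybenzylidene)-4-[2,4,6-tris(methoxymethoxy)phenyl]butane-1,4-dione | COCOc1cc(OCOC)c(C(=O)/C(=C/c2ccc(OC)cc2)C(=C/c2ccc(OC)cc2)\C(=O)c2c(OCOC)cc(OC)cc2OCOC)c(OCOC)c1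
F8 | step 8 | (2R,3S,2''R,3''S)-5,7,5''-trihydroxy-7''-methoxy-2,2''-bis(4-methoxyphenyl)-3,3''-biflavanone (enantiomer of 15) | COc1ccc([C@@H]2Oc3cc(O)cc(O)c3C(=O)[C@H]2[C@@H]2C(=O)c3c(O)cc(OC)cc3O[C@H]2c2ccc(OC)cc2)cc1
F9 | step 8 | (2S,3R,2''R,3''S)-5,7,5''-trihydroxy-7''-methoxy-2,2''-bis(4-methoxyphenyl)-3,3''-biflavanone (diastereomer of 15) | COc1ccc([C@H]2Oc3cc(O)cc(O)c3C(=O)[C@@H]2[C@@H]2C(=O)c3c(O)cc(OC)cc3O[C@H]2c2ccc(OC)cc2)cc1
F10 | step 8 | (2R,3S,2''S,3''R)-5,7,5''-trihydroxy-7''-methoxy-2,2''-bis(4-methoxyphenyl)-3,3''-biflavanone (diastereomer of 15) | COc1ccc([C@@H]2Oc3cc(O)cc(O)c3C(=O)[C@H]2[C@H]2C(=O)c3c(O)cc(OC)cc3O[C@@H]2c2ccc(OC)cc2)cc1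
F11 | step 6 | 2,2-dimethyl-6-(2-oxopropyl)-4H-1,3-dioxin-4-one | CC(=O)CC1=CC(=O)OC(C)(C)O1
F12 | step 6 | 6-[(5E,6E)-5,6-bis(4-methoxybenzylidene)-8-(4-methoxy-2-oxo-2H-pyran-6-yl)-2,4,7-trioxooctyl]-2,2-dimethyl-4H-1,3-dioxin-4-one | CC1(C)OC(CC(=O)CC(=O)/C(=C/c2ccc(OC)cc2)C(=C/c2ccc(OC)cc2)\C(=O)CC2=CC(OC)=CC(=O)O2)=CC(=O)O1
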